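The cyclohexane ring carries, on the adjacent carbons C10 and C5, two arms that both end in a former terminal alkene: the oxirane C1–C2 and the acrolein unit C4(=C3)–C15. Both are traced back to a single C1=C4 double bond held in a four-membered ring fused across C5–C10. Ethenolysis of this strained cyclobutene cleaves C1=C4 and caps C1 and C4 with the methylene carbons C2 and C3 in one operation, without touching the quaternary centre C10. The precursor is a cis-fused 6,8-dimethylbicyclo[4.2.0]oct-7-en-2-one whose cyclobutene lies anti to a C9 silyl ether; it comes from an enone–propyne photocycloaddition.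

Key step: step 5

Conventions: atoms are numbered as in the elemane skeleton (ring C5–C10; C14 = methyl on C10; C1–C2 = arm on C10; C4, C3, C15 = arm on C5; C11–C13 = lactone carbons). β is the ring face that carries C14, α the opposite face. O9 is carried as a triethylsilyl ether so that it can be unmasked beside a tert-butyldimethylsilyl ether on O6.

Assumption: the target is made as the open 6-hydroxy-15-al form as drawn; a lactol between O6 and C15 would be its ring tautomer.

Step 1
Reactants: 1 2-methylcyclohex-2-en-1-one
Product: 2 (S)-2-methylcyclohex-2-en-1-ol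
Conditions: (R)-2-methyl-CBS-oxazaborolidine (10 mol %), BH3·SMe2, THF, −20 °C
Reagents that add atoms: none
Why: CBS reduction, in which the oxazaborolidine–borane complex binds the carbonyl anti to the larger methyl-substituted alkenyl arm and delivers hydride to one face, so that the (R)-catalyst should give the (S)-allylic alcohol (the future C9).

Step 2
Reactants: 2 (S)-2-methylcyclohex-2-en-1-ol
Product: 3 (S)-triethyl[(2-methylcyclohex-2-en-1-yl)oxy]silane
Conditions: Et3SiCl, imidazole, CH2Cl2, 0 °C to rt
Reagents that add atoms: chlorotriethylsilane, CC[Si](Cl)(CC)CC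
Why: Standard silylation of a secondary alcohol, the triethylsilyl group being chosen because it can later be cleaved in the presence of a tert-butyldimethylsilyl ether.

Step 3
Reactants: 3 (S)-triethyl[(2-methylcyclohex-2-en-1-yl)oxy]silane
Product: 4 (S)-3-methyl-4-(triethylsilyloxy)cyclohex-2-en-1-one
Conditions: CrO3, 3,5-dimethylpyrazole, CH2Cl2, −20 °C
Reagents that add atoms: chromium trioxide, O=[Cr](=O)=O
Why: Allylic C–H oxidation with the CrO3–3,5-dimethylpyrazole complex should turn the ring CH2 next to the unsubstituted alkene carbon into the enone carbonyl, the other allylic C–H being a methine shielded by the silyl ether, and the stereocentre is not touched.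

Step 4
Reactants: 4 (S)-3-methyl-4-(triethylsilyloxy)cyclohex-2-en-1-one; 5 propyne
Product: 6 cis-fused 6,8-dimethyl-5-(triethylsilyloxy)bicyclo[4.2.0]oct-7-en-2-one (cyclobutene anti to the silyloxy group)
Conditions: hν (350 nm, Pyrex), excess propyne, CH2Cl2, −78 °C
Reagents that add atoms: propyne, CC#C
Why: Enone–alkyne [2+2] photocycloaddition through the enone triplet, in which propyne adds to the β-carbon C10 on the face anti to the neighbouring silyloxy group (sets C10), the four-membered ring can only close cis (sets C5), and terminal alkynes favour the head-to-head orientation that places the methyl-bearing carbon on C5; minor isomers are removed by chromatography.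

Step 5
Reactants: 6 cis-fused 6,8-dimethyl-5-(triethylsilyloxy)bicyclo[4.2.0]oct-7-en-2-one; 7 ethylene
Product: 8 2-isopropenyl-3-methyl-4-(triethylsilyloxy)-3-vinylcyclohexan-1-one (C10: CH3 β, vinyl α; C5: isopropenyl α, cis to vinyl; C9: OSiEt3 β)
Conditions: second-generation Grubbs catalyst (H2IMes)(PCy3)Cl2Ru=CHPh (5 mol %), ethylene (1 atm), CH2Cl2, 25–40 °C
Reagents that add atoms: ethylene, C=C
Why: The ruthenium methylidene formed from the precatalyst and ethylene adds across the strained C1=C4 bond, and cycloreversion of the ruthenacyclobutane opens the four-membered ring to a ruthenium alkylidene that ethylene then cleaves, so that C1 and C4 are capped by the methylene carbons C2 and C3 and the methylidene is regenerated. The closest known reaction type is the ring-opening cross-metathesis (ethenolysis) of fused cyclobutenes obtained from enone–alkyne photocycloadditions. No ring is closed and no stereocentre is created; C10 and C5 are carried over unchanged from 6, so 8 still has the isopropenyl group cis to the vinyl group (corrected in step 7). The step needs chemoselectivity for the cyclobutene over the two alkenes it produces, and this is secured by the release of roughly 30 kcal/mol of ring strain together with the low metathesis reactivity of a neopentyl vinyl group and a 1,1-disubstituted alkene. The ethylene atmosphere intercepts the opened alkylidene before it can add to a second cyclobutene, which suppresses oligomerisation, and the ketone and silyl ether are inert to the catalyst.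

Step 6
Reactants: 8 2-isopropenyl-3-methyl-4-(triethylsilyloxy)-3-vinylcyclohexan-1-one; 9 tert-butyl bromoacetate
Product: 11 tert-butyl 2-[3-isopropenyl-4-methyl-2-oxo-5-(triethylsilyloxy)-4-vinylcyclohexyl]acetate (C7 epimers; C5 isopropenyl still α), via lithium enolate 10 (not isolated)
Conditions: LiN(iPr)2, THF, −78 °C; then BrCH2CO2tBu, DMPU, −78 to −40 °C
Reagents that add atoms: tert-butyl bromoacetate, CC(C)(C)OC(=O)CBr
Why: Kinetic deprotonation by the hindered amide at the open C7 methylene (not at the C5 methine next to the quaternary centre) followed by SN2 alkylation of the enolate with the activated bromoacetate; the C7 configuration is left open because the next step sets it.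

Step 7
Reactants: 11 tert-butyl 2-[3-isopropenyl-4-methyl-2-oxo-5-(triethylsilyloxy)-4-vinylcyclohexyl]acetate (C7 epimers)
Product: 12 the same ester with C5 isopropenyl β and C7 acetate arm β (both equatorial, trans to vinyl)
Conditions: DBU (0.3 equiv), toluene, rt to 50 °C
Reagents that add atoms: none
Why: Thermodynamic epimerisation through the C6 enolate at both α-carbons should settle C5 and C7 with their substituents equatorial (only the C10 methyl stays axial), while short exposure and kinetic α-protonation keep the isopropenyl group out of conjugation.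

Step 8
Reactants: 12 equilibrated keto ester
Product: 13 tert-butyl 2-[2-hydroxy-3-isopropenyl-4-methyl-5-(triethylsilyloxy)-4-vinylcyclohexyl]acetate (6β-OH, axial)
Conditions: LiBH(s-Bu)3, THF, −78 °C; AcOH, −78 °C
Reagents that add atoms: none
Why: Bulky hydride reduction in which axial delivery on the β-face is blocked by the syn-axial C10 methyl, so hydride enters equatorially from the α-face and gives the axial 6β-alcohol, and the cold quench keeps the tert-butyl ester from lactonising onto the cis alkoxide.

Step 9
Reactants: 13 6β-alcohol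
Product: 14 6β-tert-butyldimethylsilyl ether of 13
Conditions: t-BuMe2SiOTf, 2,6-lutidine, CH2Cl2, −78 to 0 °C
Reagents that add atoms: tert-butyldimethylsilyl triflate, CC(C)(C)[Si](C)(C)OS(=O)(=O)C(F)(F)F
Why: Silyl triflate silylation with a hindered pyridine base is reactive enough for the axial, flanked hydroxyl and is non-basic, so the cis acetate arm does not lactonise and O6 stays masked until step 19.

Step 10
Reactants: 14 bis-silyl ether
Product: 15 tert-butyl 2-[2-(tert-butyldimethylsilyloxy)-5-hydroxy-3-isopropenyl-4-methyl-4-vinylcyclohexyl]acetate (9β-OH)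
Conditions: PPTS (cat.), MeOH/CH2Cl2, 0 °C to rt
Reagents that add atoms: none
Why: Acid-catalysed methanolysis cleaves the triethylsilyl ether much faster than the more hindered tert-butyldimethylsilyl ether, freeing only the C9 hydroxyl.

Step 11
Reactants: 15 9β-alcohol
Product: 16 tert-butyl 2-[2-(tert-butyldimethylsilyloxy)-3-isopropenyl-4-methyl-5-oxo-4-vinylcyclohexyl]acetate (C9 ketone)
Conditions: Dess–Martin periodinane, CH2Cl2, rt
Reagents that add atoms: none
Why: Dess–Martin oxidation of the only free secondary alcohol gives the C9 ketone under near-neutral conditions that leave both alkenes, the silyl ether and the ester untouched.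

Step 12
Reactants: 16 C9 ketone
Product: 18 8α-hydroxy C9 ketone, via potassium enolate 17 (not isolated)
Conditions: KN(SiMe3)2, THF, −78 °C; then trans-2-(phenylsulfonyl)-3-phenyloxaziridine, −78 °C; AcOH
Reagents that add atoms: 2-(phenylsulfonyl)-3-phenyloxaziridine, O=S(=O)(c1ccccc1)N1OC1c1ccccc1
Why: Enolate hydroxylation with an N-sulfonyloxaziridine, where C8 is the only enolisable position of the C9 ketone (C10 is quaternary and the ketone is more acidic than the ester) and oxygen should arrive on the α-face because the β-face of the enolate is screened by the axial C10 methyl, the axial C6 silyloxy group and the C7 arm, giving the equatorial 8α-alcohol.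

Step 13
Reactants: 18 8α-hydroxy C9 ketone
Product: 19 8α,9α-diol (tert-butyl ester, 6β-OSi)
Conditions: LiBH(s-Bu)3 (excess), THF, −78 °C; AcOH
Reagents that add atoms: none
Why: Bulky hydride reduction by equatorial (β-face) attack, as with 2,2-disubstituted cyclohexanones, should give the axial 9α-alcohol cis to the 8α-hydroxyl.

Step 14
Reactants: 19 8α,9α-diol
Product: 20 trans-fused 8α,12-lactone: 4-(tert-butyldimethylsilyloxy)-7-hydroxy-5-isopropenyl-6-methyl-6-vinylhexahydro-1-benzofuran-2(3H)-one (6β-OSi; 9α-OH)
Conditions: t-BuOK (0.2 equiv), THF, 0 °C to rt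
Reagents that add atoms: none
Why: Base-catalysed intramolecular transesterification in which the 8α-alkoxide, trans-diequatorial to the C7 acetate arm, closes the five-membered lactone and expels tert-butoxide, while O9 lies on the face opposite to the arm and cannot reach the ester and O6 is silylated.

Step 15
Reactants: 20 8α,12-lactone
Product: 22 11-(dimethylaminomethyl) lactone (C11 epimers), via dilithium alkoxide enolate 21 (not isolated)
Conditions: LiN(iPr)2 (2.2 equiv), THF, −78 °C; then CH2=NMe2+ I−, −78 to 0 °C
Reagents that add atoms: dimethyl(methylidene)ammonium iodide, C=[N+](C)C.[I-]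
Why: Mannich reaction of the lactone enolate (the C9 hydroxyl being carried as its alkoxide) with the preformed iminium salt attaches the aminomethyl carbon C13 to C11, and the new C11 centre is lost in the next step.

Step 16
Reactants: 22 Mannich base
Product: 24 α-methylene lactone (C11=C13; 6β-OSi; 9α-OH; isopropenyl and vinyl intact), via trimethylammonium iodide 23 (not isolated)
Conditions: MeI, MeOH, rt; then NaHCO3 (aq), EtOAc, rt
Reagents that add atoms: none
Why: Exhaustive methylation of the amine followed by base-induced Hofmann-type elimination of trimethylamine from the β-ammonium lactone gives the exocyclic methylene.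

Step 17
Reactants: 24 α-methylene lactone
Product: 25 enal: the C5 arm is now C(=CH2)CHO (C15 aldehyde)
Conditions: SeO2, 1,4-dioxane, 80 °C
Reagents that add atoms: selenium dioxide, O=[Se]=O
Why: Selenium dioxide allylic oxidation (ene reaction, [2,3]-sigmatropic shift, then oxidation of the allylic alcohol) converts the isopropenyl methyl C15 into the aldehyde, since the only other allylic C–H on this alkene is the hindered C5 methine, the vinyl group has none, and the methylene lactone is electron-poor.

Step 18
Reactants: 25 enal with free 9α-OH; 26 angelic acid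
Product: 28 9α-angelate of 25 (6β-OSi), via mixed anhydride 27 (not isolated)
Conditions: 26, 2,4,6-Cl3C6H2COCl, Et3N, toluene, rt; then 25, 80 °C
Reagents that add atoms: angelic acid, C/C=C(/C)C(=O)O
Why: Yamaguchi esterification, in which the preformed mixed anhydride acylates the hindered axial hydroxyl on heating without a nucleophilic catalyst, conditions under which the angeloyl group is transferred without Z-to-E isomerisation.

Step 19
Reactants: 28 silyl-protected angelate
Product: 29 6β-alcohol: 9α-angeloyloxy-6β-hydroxy-15-oxoelema-1,3,11(13)-trien-12,8α-olide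
Conditions: HF·pyridine, pyridine, THF, 0 °C to rt
Reagents that add atoms: none
Why: Fluoride-mediated cleavage of the silyl ether in a weakly acidic, buffered medium leaves the angelate, enal and methylene lactone unchanged and is carried out before the acid-sensitive oxirane exists.

Step 20
Reactants: 29 vinyl compound
Product: 30 target, (1R)-1,2-epoxy-6β-hydroxy-15-oxoelema-3,11(13)-dien-12,8α-olide 9α-angelate
Conditions: Ti(OiPr)4 (10 mol %), chiral salalen ligand (antipode that gives (R)-1,2-epoxyalkanes from 1-alkenes), 30 % aq. H2O2, CH2Cl2, rt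
Reagents that add atoms: hydrogen peroxide, OO
Why: Titanium–salalen-catalysed asymmetric epoxidation of an unconjugated terminal alkene with hydrogen peroxide, in which the electrophilic titanium peroxo species reacts only with the electron-rich vinyl group (the enal, methylene lactone and angelate alkenes are electron-poor) and the chiral ligand rather than the substrate selects the alkene face, giving the (R)-oxirane at C1.

Compound list
1 | 2-methylcyclohex-2-en-1-one | CC1=CCCCC1=O | starting material
2 | (S)-2-methylcyclohex-2-en-1-ol | C1CC[C@H](O)C(C)=C1 | intermediate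
3 | (S)-triethyl[(2-methylcyclohex-2-en-1-yl)oxy]silane | C1CC[C@H](O[Si](CC)(CC)CC)C(C)=C1 | intermediate
4 | (S)-3-methyl-4-(triethylsilyloxy)cyclohex-2-en-1-one | O=C1CC[C@H](O[Si](CC)(CC)CC)C(C)=C1 | intermediate
5 | propyne | CC#C | starting material
6 | cis-fused 6,8-dimethyl-5-(triethylsilyloxy)bicyclo[4.2.0]oct-7-en-2-one, cyclobutene anti to OSiEt3 (C10: CH3 β, C1 α; H5 β; OSiEt3 β) | O=C1CC[C@H](O[Si](CC)(CC)CC)[C@@]2(C)C=C(C)[C@@H]12 | intermediate (key-step precursor)
7 | ethylene | C=C | starting material
8 | 2-isopropenyl-3-methyl-4-(triethylsilyloxy)-3-vinylcyclohexan-1-one (C10: CH3 β, vinyl α; C5 isopropenyl α; C9 OSiEt3 β) | O=C1CC[C@H](O[Si](CC)(CC)CC)[C@@](C)(C=C)[C@H]1C(C)=C | intermediate (key-step product)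
9 | tert-butyl bromoacetate | CC(C)(C)OC(=O)CBr | starting material
10 | lithium enolate of 8 (C6–O–Li, C6=C7) | [Li+].[O-]C1=CC[C@H](O[Si](CC)(CC)CC)[C@@](C)(C=C)[C@H]1C(C)=C | intermediate
11 | tert-butyl 2-[3-isopropenyl-4-methyl-2-oxo-5-(triethylsilyloxy)-4-vinylcyclohexyl]acetate, C5 isopropenyl α, C7 epimers | C2C(CC(=O)OC(C)(C)C)C(=O)[C@H](C(C)=C)[C@](C)(C=C)[C@H]2O[Si](CC)(CC)CC | intermediate
12 | same ester, C5 isopropenyl β and C7 arm β (all-equatorial, trans to vinyl) | C2[C@@H](CC(=O)OC(C)(C)C)C(=O)[C@@H](C(C)=C)[C@](C)(C=C)[C@H]2O[Si](CC)(CC)CC | intermediate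
13 | 6β-alcohol (axial OH) of 12 | C2[C@@H](CC(=O)OC(C)(C)C)[C@@H](O)[C@@H](C(C)=C)[C@](C)(C=C)[C@H]2O[Si](CC)(CC)CC | intermediate
14 | 6β-tert-butyldimethylsilyl ether, 9β-triethylsilyl ether | C2[C@@H](CC(=O)OC(C)(C)C)[C@@H](O[Si](C)(C)C(C)(C)C)[C@@H](C(C)=C)[C@](C)(C=C)[C@H]2O[Si](CC)(CC)CC | intermediate
15 | 9β-alcohol, 6β-OSi(t-Bu)Me2 | C2[C@@H](CC(=O)OC(C)(C)C)[C@@H](O[Si](C)(C)C(C)(C)C)[C@@H](C(C)=C)[C@](C)(C=C)[C@H]2O | intermediate
16 | C9 ketone, 6β-OSi(t-Bu)Me2 | C2[C@@H](CC(=O)OC(C)(C)C)[C@@H](O[Si](C)(C)C(C)(C)C)[C@@H](C(C)=C)[C@](C)(C=C)C2=O | intermediate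
17 | potassium enolate of 16 (C8=C9–OK) | [K+].[O-]C1=C[C@@H](CC(=O)OC(C)(C)C)[C@@H](O[Si](C)(C)C(C)(C)C)[C@@H](C(C)=C)[C@]1(C)C=C | intermediate
18 | 8α-hydroxy C9 ketone | O[C@@H]2[C@@H](CC(=O)OC(C)(C)C)[C@@H](O[Si](C)(C)C(C)(C)C)[C@@H](C(C)=C)[C@](C)(C=C)C2=O | intermediate
19 | 8α,9α-diol tert-butyl ester | O[C@@H]2[C@@H](CC(=O)OC(C)(C)C)[C@@H](O[Si](C)(C)C(C)(C)C)[C@@H](C(C)=C)[C@](C)(C=C)[C@@H]2O | intermediate
20 | trans-fused 8α,12-lactone, 6β-OSi(t-Bu)Me2, 9α-OH, isopropenyl and vinyl arms | C1C(=O)O[C@@H]2[C@@H]1[C@@H](O[Si](C)(C)C(C)(C)C)[C@@H](C(C)=C)[C@](C)(C=C)[C@@H]2O | intermediate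
21 | dilithium C9-alkoxide lactone enolate of 20 | [Li+].[Li+].C1=C([O-])O[C@@H]2[C@@H]1[C@@H](O[Si](C)(C)C(C)(C)C)[C@@H](C(C)=C)[C@](C)(C=C)[C@@H]2[O-] | intermediate
22 | 11-(dimethylaminomethyl) lactone, C11 epimers | CN(C)CC1C(=O)O[C@@H]2[C@@H]1[C@@H](O[Si](C)(C)C(C)(C)C)[C@@H](C(C)=C)[C@](C)(C=C)[C@@H]2O | intermediate
23 | trimethylammonium iodide of 22 | C[N+](C)(C)CC1C(=O)O[C@@H]2[C@@H]1[C@@H](O[Si](C)(C)C(C)(C)C)[C@@H](C(C)=C)[C@](C)(C=C)[C@@H]2O.[I-] | intermediate
24 | α-methylene 8α,12-lactone, 6β-OSi(t-Bu)Me2, 9α-OH | C=C1C(=O)O[C@@H]2[C@@H]1[C@@H](O[Si](C)(C)C(C)(C)C)[C@@H](C(C)=C)[C@](C)(C=C)[C@@H]2O | intermediate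
25 | 15-al (C5 arm = 2-propenal-2-yl), otherwise as 24 | C=C1C(=O)O[C@@H]2[C@@H]1[C@@H](O[Si](C)(C)C(C)(C)C)[C@@H](C(=C)C=O)[C@](C)(C=C)[C@@H]2O | intermediate
26 | angelic acid, (Z)-2-methylbut-2-enoic acid | C/C=C(/C)C(=O)O | starting material
27 | angelic 2,4,6-trichlorobenzoic anhydride | C/C=C(/C)C(=O)OC(=O)c1c(Cl)cc(Cl)cc1Cl | intermediate
28 | 9α-angelate of 25, 6β-OSi(t-Bu)Me2 | C=C1C(=O)O[C@@H]2[C@@H]1[C@@H](O[Si](C)(C)C(C)(C)C)[C@@H](C(=C)C=O)[C@](C)(C=C)[C@@H]2OC(=O)/C(C)=C\C | intermediate
29 | 9α-angeloyloxy-6β-hydroxy-15-oxoelema-1,3,11(13)-trien-12,8α-olide | C=C1C(=O)O[C@@H]2[C@@H]1[C@@H](O)[C@@H](C(=C)C=O)[C@](C)(C=C)[C@@H]2OC(=O)/C(C)=C\C | intermediate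
30 | CNP0130022.2, (1R)-1,2-epoxy-6β-hydroxy-15-oxoelema-3,11(13)-dien-12,8α-olide 9α-angelate | C=C1C(=O)O[C@@H]2[C@@H]1[C@@H](O)[C@@H](C(=C)C=O)[C@](C)([C@@H]1CO1)[C@@H]2OC(=O)/C(C)=C\C | target

Total step count: 20. Longest linear sequence: 20 steps (from 1).

Steps most likely to fail

1. Step 20 (epoxidation). Oxygen transfer to the neopentyl vinyl group may be slow. The substrate's own facial bias (approach past H9, or delivery from an oxygen on C9, places C2 next to H9 and leads to the C1 epimer) may also not be fully overridden by the ligand, giving poor facial selectivity. The fallback replaces asymmetric oxygen transfer by resolution of the oxirane. Setting out from 29, dimethyldioxirane (acetone, 0 °C) would epoxidise the vinyl group without face control to the C1-epimeric oxirane mixture F1. Hydrolytic kinetic resolution with (salen)Co(OAc) (trivalent cobalt; the catalyst antipode that hydrates the (1S)-oxirane) and a sub-stoichiometric amount of water would then open only the unwanted epimer to its diol and leave 30, where the fallback rejoins the route.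

2. Step 18 (angeloylation). Acylation of the hindered axial 9α-hydroxyl may stall, or forcing conditions may isomerise the angeloyl group to tigloyl. The fallback builds the Z-alkene on the molecule instead of transferring it. Setting out from 24 (before the aldehyde exists), esterification with 2-[bis(2,2,2-trifluoroethoxy)phosphoryl]propanoic acid (DCC, DMAP, CH2Cl2) would give the phosphonopropanoate F2. Still–Gennari olefination with acetaldehyde (KN(SiMe3)2, 18-crown-6, THF, −78 °C) would give the (Z)-2-methylbut-2-enoate F3, and SeO2 oxidation as in step 17 would return to the route at 28.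

3. Step 3 (allylic oxidation). Oxidation may attack the silyloxy-bearing allylic C–H, with loss of the stereocentre, or over-oxidise the ring. The fallback is a 1,3-oxidative transposition. Setting out from 3, epoxidation (mCPBA, CH2Cl2) would give the epoxide F4. Opening at the less substituted carbon with PhSeNa (PhSeSePh, NaBH4, EtOH) would give the hydroxy selenide F5, and oxidation with H2O2 with syn-elimination the tertiary allylic alcohol F6. Oxidation with pyridinium chlorochromate, C5H5NH[CrO3Cl], with allylic transposition would give 4, where the route continues.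

Further compounds
F1 | step 20 | C1-epimer mixture of the oxirane (30 and its (1S)-epimer) | C=C1C(=O)O[C@@H]2[C@@H]1[C@@H](O)[C@@H](C(=C)C=O)[C@](C)(C1CO1)[C@@H]2OC(=O)/C(C)=C\C
F2 | step 18 | 9α-{2-[bis(2,2,2-trifluoroethoxy)phosphoryl]propanoate} of 24 | C=C1C(=O)O[C@@H]2[C@@H]1[C@@H](O[Si](C)(C)C(C)(C)C)[C@@H](C(C)=C)[C@](C)(C=C)[C@@H]2OC(=O)C(C)P(=O)(OCC(F)(F)F)OCC(F)(F)F
F3 | step 18 | 9α-angelate of 24 (isopropenyl arm intact) | C=C1C(=O)O[C@@H]2[C@@H]1[C@@H](O[Si](C)(C)C(C)(C)C)[C@@H](C(C)=C)[C@](C)(C=C)[C@@H]2OC(=O)/C(C)=C\C
F4 | step 3 | 2,3-epoxide of 3, triethyl[(1-methyl-7-oxabicyclo[4.1.0]heptan-2-yl)oxy]silane | CC12OC1CCC[C@@H]2O[Si](CC)(CC)CC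
F5 | step 3 | 1-methyl-2-(phenylselanyl)-6-(triethylsilyloxy)cyclohexan-1-ol | CC1(O)C([Se]c2ccccc2)CCC[C@@H]1O[Si](CC)(CC)CC
F6 | step 3 | 1-methyl-6-(triethylsilyloxy)cyclohex-2-en-1-ol | CC1(O)C=CCC[C@@H]1O[Si](CC)(CC)CC
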